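**Retrosynthetic overview**
1. The last bond made is C4 of upper ring C to C8 of lower ring D. It comes from a one-flask anti hydroxy-arylation of the C3=C4 double bond of an (S)-flav-3-ene with 5,7,3',4'-tetra-O-benzylcatechin: dimethyldioxirane builds a 3,4-oxirane (a ring absent from the target), and its strain-release Friedel–Crafts opening forms the C–C bond and frees the 3-hydroxyl. Eight benzyl ethers then leave together.
2. Enabling feature: C4 of ring C is benzylic to ring A and tied through C4a to O7 (para) and O1 (ortho, via C8a), so the oxirane opens only at C4, as a masked quinone methide. C8 of ring D, between O7 and the tied-back ring oxygen O1 of the catechin unit, is the most accessible nucleophilic carbon of that ring.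
3. Stereorelay in the upper unit: C2 (set by the catalyst) → C3 (epoxidation anti to the C2 aryl group) → C4 (inversion on ring opening). The catechin stereocentres are bought.
4. Ring order: rings A and B and the whole catechin unit (rings D, E, F) come from commercial materials. Ring C is closed by ring-closing metathesis of an (S)-1-arylallyl 2-vinylaryl ether made by iridium-catalysed asymmetric allylic etherification. The oxirane is formed and opened in the key step, and no ring is formed after it.
5. Fragments: the flav-3-ene from 3,4,5-trihydroxybenzaldehyde and 4-(benzyloxy)-2-hydroxybenzaldehyde (seven steps), the nucleophile from (+)-catechin (one step).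

Key step: step 9

Remark: ring letters are A (benzo ring), B (aryl ring) and C (pyran ring) for the upper unit and D, E and F in the same sense for the catechin unit; flavan atom numbers are used for both units.

**Route**

Step 1
Reactants: 1 3,4,5-trihydroxybenzaldehyde
Product: 2 3,4,5-tris(benzyloxy)benzaldehyde
Conditions: BnBr (3.6 equiv), K2CO3, DMF, 60 °C, N2
Reagents that add atoms: benzyl bromide, BrCc1ccccc1
Why: Williamson ether synthesis on the three phenols; benzyl is chosen so that all phenol protecting groups of the route can leave together by hydrogenolysis at the end.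

Step 2
Reactants: 2 3,4,5-tris(benzyloxy)benzaldehyde
Product: 3 ethyl (2E)-3-[3,4,5-tris(benzyloxy)phenyl]prop-2-enoate
Conditions: (EtO)2P(O)CH2CO2Et, NaH, THF, 0 → 23 °C
Reagents that add atoms: triethyl phosphonoacetate, CCOC(=O)CP(=O)(OCC)OCC
Why: Horner–Wadsworth–Emmons olefination of the aromatic aldehyde with the stabilised phosphonate anion should give the (E)-cinnamate.

Step 3
Reactants: 3 ethyl (2E)-3-[3,4,5-tris(benzyloxy)phenyl]prop-2-enoate
Product: 4 (2E)-3-[3,4,5-tris(benzyloxy)phenyl]prop-2-en-1-ol
Conditions: i-Bu2AlH (2.3 equiv), CH2Cl2, −78 °C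
Reagents that add atoms: none
Why: 1,2-reduction of the conjugated ester by the aluminium hydride at low temperature should give the (E)-allylic alcohol without touching the alkene or the benzyl ethers.

Step 4
Reactants: 4 (2E)-3-[3,4,5-tris(benzyloxy)phenyl]prop-2-en-1-ol
Product: 5 methyl (2E)-3-[3,4,5-tris(benzyloxy)phenyl]prop-2-en-1-yl carbonate
Conditions: ClCO2Me, pyridine, CH2Cl2, 0 °C
Reagents that add atoms: methyl chloroformate, COC(=O)Cl
Why: O-acylation of the primary allylic alcohol gives the linear methyl carbonate, the usual leaving group for iridium-catalysed allylic substitution.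

Step 5
Reactants: 6 4-(benzyloxy)-2-hydroxybenzaldehyde
Product: 7 5-(benzyloxy)-2-ethenylphenol
Conditions: Ph3PCH3Br (2.5 equiv), KOt-Bu (2.5 equiv), THF, 0 → 23 °C; used at once
Reagents that add atoms: methyltriphenylphosphonium bromide, C[P+](c1ccccc1)(c1ccccc1)c1ccccc1.[Br-]
Why: Wittig methylenation of the salicylaldehyde with excess ylide (one equivalent of base is taken up by the phenol) should give the 2-vinylphenol.

Step 6
Reactants: 5 methyl (2E)-3-[3,4,5-tris(benzyloxy)phenyl]prop-2-en-1-yl carbonate; 7 5-(benzyloxy)-2-ethenylphenol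
Product: 9 4-(benzyloxy)-1-ethenyl-2-({(1S)-1-[3,4,5-tris(benzyloxy)phenyl]prop-2-en-1-yl}oxy)benzene, via lithium aryloxide 8 (not isolated)
Conditions: 7, n-BuLi (1.0 equiv), THF, −78 → 23 °C; then [Ir(cod)Cl]2 (2 mol %), (Sa,Sc,Sc)-O,O'-(1,1'-binaphthyl-2,2'-diyl) N,N-bis(1-phenylethyl)phosphoramidite (4 mol %), 5, THF, 50 °C
Reagents that add atoms: none
Why: Iridium-catalysed asymmetric allylic etherification: aryloxide 8 attacks the aryl-substituted terminus of the phosphoramidite-ligated iridium allyl intermediate, and the (Sa,Sc,Sc) ligand is the enantiomer that should deliver oxygen nucleophiles to give the branched (S) ether, whose stereocentre becomes C2 of ring C.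

Step 7
Reactants: 9 4-(benzyloxy)-1-ethenyl-2-({(1S)-1-[3,4,5-tris(benzyloxy)phenyl]prop-2-en-1-yl}oxy)benzene
Product: 10 (2S)-7-(benzyloxy)-2-[3,4,5-tris(benzyloxy)phenyl]-2H-chromene
Conditions: second-generation Grubbs catalyst RuCl2(=CHPh)(H2IMes)(PCy3) (3 mol %), 1,4-benzoquinone (10 mol %), CH2Cl2, 40 °C, dark
Reagents that add atoms: none
Why: Ring-closing metathesis of the styrene and the allyl ether alkene closes ring C as a six-membered 2H-chromene with loss of ethene and leaves the C2 stereocentre untouched.

Step 8
Reactants: 11 (+)-catechin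
Product: 12 (2R,3S)-5,7-bis(benzyloxy)-2-[3,4-bis(benzyloxy)phenyl]chroman-3-ol
Conditions: BnBr (4.4 equiv), K2CO3, DMF, 0 → 23 °C, N2
Reagents that add atoms: benzyl bromide, BrCc1ccccc1
Why: Williamson etherification under mild carbonate conditions benzylates the four phenols and leaves the secondary 3-hydroxyl and both stereocentres untouched.

Step 9
Reactants: 10 (2S)-7-(benzyloxy)-2-[3,4,5-tris(benzyloxy)phenyl]-2H-chromene; 12 (2R,3S)-5,7-bis(benzyloxy)-2-[3,4-bis(benzyloxy)phenyl]chroman-3-ol
Product: 14 octa-O-benzyl robinetinidol-(4α,8)-catechin, via trans-epoxide 13 (not isolated)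
Conditions: DMDO (1.1 equiv, dried acetone solution), CH2Cl2, −40 → 0 °C, dark; volatiles removed at 0 °C; then slow addition to 12 (3 equiv), BF3·OEt2 (0.2 equiv), 4 Å MS, CH2Cl2, −78 → −40 °C; NaHCO3
Reagents that add atoms: dimethyldioxirane, CC1(C)OO1
Why: Dimethyldioxirane transfers oxygen to the electron-rich cis C3=C4 bond on the face anti to the C2 aryl group, as in the known anti dihydroxylation of flav-3-enes, giving trans-epoxide 13 and fixing C3 as 3S with its oxygen trans to the aryl group. BF3 then activates the strained oxirane, whose C4–O bond alone lengthens because it is benzylic to ring A and conjugated with O7 (para to C4a) and O1 (ortho, via C8a), and C8 of ring D of 12 attacks C4 from the face opposite the departing oxygen; the closest known reaction types are the Lewis-acid Friedel–Crafts opening of styrene-type and chromene oxides by electron-rich arenes and the flavan-3,4-diol/flavan-3-ol condensation. No ring is closed in this step: the three-membered ring is opened, and its strain (about 27 kcal/mol) should pay for the C–C bond at −78 °C with substoichiometric acid. C4 is set by inversion at the epoxide carbon (4S, new aryl group trans to the 3-hydroxyl and cis to the C2 aryl group), and a fully ionised C4 cation should give the same 3,4-trans product because the BF3-bound 3-oxygen blocks the other face. The step needs opening at C4 and not C3 (secured by the ring A oxygens), attack by C8 and not C6 (C6 lies between two benzyloxy groups, C8 between one benzyloxy group and the ring oxygen), and C- over O-alkylation and mono- over oligo-alkylation (secured by the irreversibility of C–C formation, the excess of 12 and the slow addition of 13).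

Step 10
Reactants: 14 octa-O-benzyl robinetinidol-(4α,8)-catechin
Product: 15 robinetinidol-(4α,8)-catechin
Conditions: H2 (1 atm), Pd(OH)2/C, THF/MeOH/H2O, 23 °C; filtration under argon, lyophilisation
Reagents that add atoms: none
Why: Hydrogenolysis of the eight aryl benzyl ethers under neutral conditions should free the phenols, while the cyclic benzylic C2–O1 ethers and the C4–C8 bond of flavans are known to survive these conditions.

**Compound list**
1 | 3,4,5-trihydroxybenzaldehyde | O=Cc1cc(O)c(O)c(O)c1 | starting material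
2 | 3,4,5-tris(benzyloxy)benzaldehyde | O=Cc1cc(OCc2ccccc2)c(OCc2ccccc2)c(OCc2ccccc2)c1 | intermediate
3 | ethyl (2E)-3-[3,4,5-tris(benzyloxy)phenyl]prop-2-enoate | CCOC(=O)/C=C/c1cc(OCc2ccccc2)c(OCc2ccccc2)c(OCc2ccccc2)c1 | intermediate
4 | (2E)-3-[3,4,5-tris(benzyloxy)phenyl]prop-2-en-1-ol | OC/C=C/c1cc(OCc2ccccc2)c(OCc2ccccc2)c(OCc2ccccc2)c1 | intermediate
5 | methyl (2E)-3-[3,4,5-tris(benzyloxy)phenyl]prop-2-en-1-yl carbonate | COC(=O)OC/C=C/c1cc(OCc2ccccc2)c(OCc2ccccc2)c(OCc2ccccc2)c1 | intermediate
6 | 4-(benzyloxy)-2-hydroxybenzaldehyde | O=Cc1ccc(OCc2ccccc2)cc1O | starting material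
7 | 5-(benzyloxy)-2-ethenylphenol | C=Cc1ccc(OCc2ccccc2)cc1O | intermediate
8 | lithium 5-(benzyloxy)-2-ethenylphenolate | [Li+].[O-]c1cc(OCc2ccccc2)ccc1C=C | intermediate
9 | 4-(benzyloxy)-1-ethenyl-2-({(1S)-1-[3,4,5-tris(benzyloxy)phenyl]prop-2-en-1-yl}oxy)benzene | O(Cc3ccccc3)c1ccc(C=C)c(c1)O[C@H](c1cc(OCc3ccccc3)c(OCc3ccccc3)c(OCc3ccccc3)c1)C=C | intermediate
10 | (2S)-7-(benzyloxy)-2-[3,4,5-tris(benzyloxy)phenyl]-2H-chromene | O(Cc3ccccc3)c1ccc2c(c1)O[C@H](c1cc(OCc3ccccc3)c(OCc3ccccc3)c(OCc3ccccc3)c1)C=C2 | intermediate
11 | (+)-catechin, (2R,3S)-2-(3,4-dihydroxyphenyl)chromane-3,5,7-triol | Oc1cc(O)c2c(c1)O[C@H](c1ccc(O)c(O)c1)[C@@H](O)C2 | starting material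
12 | (2R,3S)-5,7-bis(benzyloxy)-2-[3,4-bis(benzyloxy)phenyl]chroman-3-ol (5,7,3',4'-tetra-O-benzylcatechin) | O(Cc3ccccc3)c1cc(OCc3ccccc3)c2c(c1)O[C@H](c1ccc(OCc3ccccc3)c(OCc3ccccc3)c1)[C@@H](O)C2 | intermediate
13 | (2R,3S,4S)-7-(benzyloxy)-3,4-epoxy-2-[3,4,5-tris(benzyloxy)phenyl]chromane (oxirane trans to the C2 aryl group) | O(Cc3ccccc3)c1ccc2c(c1)O[C@H](c1cc(OCc3ccccc3)c(OCc3ccccc3)c(OCc3ccccc3)c1)[C@H]1O[C@H]12 | intermediate
14 | (2R,3S,4S)-7-(benzyloxy)-4-{(2R,3S)-5,7-bis(benzyloxy)-2-[3,4-bis(benzyloxy)phenyl]-3-hydroxychroman-8-yl}-2-[3,4,5-tris(benzyloxy)phenyl]chroman-3-ol (octa-O-benzyl robinetinidol-(4α,8)-catechin) | O(Cc3ccccc3)c1ccc2c(c1)O[C@H](c1cc(OCc3ccccc3)c(OCc3ccccc3)c(OCc3ccccc3)c1)[C@@H](O)[C@@H]2c1c(OCc3ccccc3)cc(OCc3ccccc3)c2c1O[C@H](c1ccc(OCc3ccccc3)c(OCc3ccccc3)c1)[C@@H](O)C2 | intermediate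
15 | robinetinidol-(4α,8)-catechin | Oc1ccc2c(c1)O[C@H](c1cc(O)c(O)c(O)c1)[C@@H](O)[C@@H]2c1c(O)cc(O)c2c1O[C@H](c1ccc(O)c(O)c1)[C@@H](O)C2 | target

**Totals**
Total step count: 10. Longest linear sequence: 8 steps (steps 1, 2, 3, 4, 6, 7, 9 and 10).

**Steps most likely to fail, with fallbacks**

1. Step 9 (oxirane formation and Friedel–Crafts opening). What may go wrong: the activated oxirane may rearrange by 1,2-hydride shift to the flavan-3-one, lose stereospecificity through full ionisation, or alkylate the first-formed product a second time. The fallback uses known chemistry, sets out from 10 and comes back at 14. Dihydroxylation of 10 with catalytic OsO4 and N-methylmorpholine N-oxide in acetone/water, which on flav-3-enes adds anti to the C2 aryl group, should give (2R,3S,4S)-7-(benzyloxy)-2-[3,4,5-tris(benzyloxy)phenyl]chromane-3,4-diol F1. Ionisation of its benzylic 4-hydroxyl with Me3SiOTf in CH2Cl2 at −78 °C in the presence of excess 12 (the flavan-3,4-diol/flavan-3-ol condensation, attack trans to the 3-oxygen) should then give 14.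

2. Step 6 (iridium-catalysed etherification). What may go wrong: loss of branched selectivity or of enantiomeric purity through reversible ionisation of the very electron-rich ether, or polymerisation of the vinylphenol before it reacts. The fallback sets out from 2 and 6 and comes back at 10, so it bypasses 7, 8 and 9. Wittig reaction of 2 with (triphenylphosphoranylidene)acetaldehyde in toluene at 80 °C should give (2E)-3-[3,4,5-tris(benzyloxy)phenyl]prop-2-enal F2. Domino oxa-Michael/aldol condensation of F2 with 6, catalysed by (S)-α,α-diphenylprolinol trimethylsilyl ether and 2-nitrobenzoic acid in toluene, should give (2R)-7-(benzyloxy)-2-[3,4,5-tris(benzyloxy)phenyl]-2H-chromene-3-carbaldehyde F3; the iminium shielding model predicts addition of the phenol oxygen to the face of the β-carbon remote from the catalyst's diphenyl(silyloxy)methyl group. Tsuji–Wilkinson decarbonylation with RhCl(PPh3)3 in toluene at the lowest workable temperature should then give 10.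

3. Step 10 (global debenzylation). What may go wrong: incomplete cleavage of the eight ethers, or oxidative degradation of the free polyphenol on the catalyst surface. The fallback sets out from 14 and comes back at 15 by heterolytic instead of reductive cleavage: BCl3 with pentamethylbenzene as a non-basic benzyl-cation scavenger in CH2Cl2 at −78 °C, followed by a methanol quench. The interflavan bond of the 5-deoxy series is comparatively acid-stable, and this fallback makes no new compound (F0).

Further compounds
F1 | step 9 | (2R,3S,4S)-7-(benzyloxy)-2-[3,4,5-tris(benzyloxy)phenyl]chromane-3,4-diol | O(Cc3ccccc3)c1ccc2c(c1)O[C@H](c1cc(OCc3ccccc3)c(OCc3ccccc3)c(OCc3ccccc3)c1)[C@@H](O)[C@H]2O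
F2 | step 6 | (2E)-3-[3,4,5-tris(benzyloxy)phenyl]prop-2-enal | O=C/C=C/c1cc(OCc2ccccc2)c(OCc2ccccc2)c(OCc2ccccc2)c1
F3 | step 6 | (2R)-7-(benzyloxy)-2-[3,4,5-tris(benzyloxy)phenyl]-2H-chromene-3-carbaldehyde | O(Cc3ccccc3)c1ccc2c(c1)O[C@H](c1cc(OCc3ccccc3)c(OCc3ccccc3)c(OCc3ccccc3)c1)C(C=O)=C2
F0 | step 10 | none | none
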